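**Plan**

1. Numbering: C1 (ring B CH bearing C11H2O), C2, C3, C4 (alkene carbon bearing the quaternary carbon Cq of ring C), C5, C6, C7 (lactone α-CH), C8 (lactone C=O), C9 (lactone OCH), C10 (ring-fusion CH); ring A = C5-C6-C7-C9-C10, ring B = C1-C2-C3-C4-C5-C10, ring C = 1,3,3-trimethylcyclohexyl; β = the face of ring A that carries H10 in the target (C8 and O9 are β, C1 is α).
2. Enabling feature: O9 and O11 stand 1,4 to each other across the C10-C1 bond, so C10 and C1 are both enol-ether (donor) carbons; one-electron oxidation of the C9 dienol ether turns C10 into an acceptor and lets ring B close.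
3. Cuts (retro): butyrate O-acyl and lactone O9-C8; C1-C10 (ring B, anodic coupling); C5-C10 (ring A, vinyllithium alkylation); C6-C7 (lactone enolate alkylation); C3-C4 and C5-I (carbocupration of an ynoate); Cq-C4 (Johnson-Claisen on isophorol).
4. Forward order: ring C with Cq, then the tetrasubstituted C4=C5 alkene of fixed geometry, then ring A, then ring B (key step), last the β-lactone.
5. Stereochemistry: Cq from (R)-isophorol by [3,3] chirality transfer; C7 from (S)-3-hydroxy-γ-butyrolactone by trans alkylation; C10 and C1 in the key step under control of C7; C9 by hydride addition anti to the C7 arm; alkene geometry from syn carbocupration and retentive iodination.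

Key step: step 21

Remark: the locants and the α/β convention of line 1 are also used for open-chain intermediates.
Assumption: the methyl enol ether is carried as the (E) isomer; a minor (Z) content would give the same acetal, because C11 stops being stereogenic when methanol adds.

**Route**

Step 1
Reactants: 1 isophorone (3,5,5-trimethylcyclohex-2-en-1-one)
Product: 2 (R)-isophorol, (1R)-3,5,5-trimethylcyclohex-2-en-1-ol
Conditions: (S)-2-methyl-CBS-oxazaborolidine (10 mol %), catecholborane, toluene, −78 °C
Reagents that add atoms: none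
Why: Corey–Bakshi–Shibata reduction, in which the alkene-bearing side of the carbonyl plays the large group in the oxazaborolidine–borane complex, so hydride should reach one face and give the (R) allylic alcohol.

Step 2
Reactants: 2 (R)-isophorol; 3 triethyl orthoacetate
Product: 5 ethyl 2-[(1R)-1,5,5-trimethylcyclohex-2-en-1-yl]acetate, via mixed ketene acetal 4 (not isolated)
Conditions: 3 (6 equiv), EtCO2H (cat.), 140 °C, EtOH distilled off
Reagents that add atoms: triethyl orthoacetate (3), CCOC(C)(OCC)OCC
Why: Johnson–Claisen rearrangement; the ketene acetal rearranges through a chair on the ring face of the breaking C–O bond, so the carbinol configuration is transferred to the (R) quaternary carbon Cq.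

Step 3
Reactants: 5 ethyl 2-[(1R)-1,5,5-trimethylcyclohex-2-en-1-yl]acetate
Product: 6 ethyl 2-[(1R)-1,3,3-trimethylcyclohexyl]acetate
Conditions: H2 (1 atm), 10% Pd on carbon, EtOAc, rt
Reagents that add atoms: none
Why: Heterogeneous hydrogenation of the disubstituted ring alkene, which leaves the ester and Cq untouched.

Step 4
Reactants: 6 ethyl 2-[(1R)-1,3,3-trimethylcyclohexyl]acetate
Product: 7 2-[(1R)-1,3,3-trimethylcyclohexyl]acetaldehyde
Conditions: i-Bu2AlH (1.05 equiv), CH2Cl2, −78 °C; aqueous potassium sodium tartrate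
Reagents that add atoms: none
Why: Partial reduction of an ester; the aluminium hemiacetal is stable at −78 °C and should release the aldehyde only on work-up.

Step 5
Reactants: 7 2-[(1R)-1,3,3-trimethylcyclohexyl]acetaldehyde
Product: 9 (1R)-1-ethynyl-1,3,3-trimethylcyclohexane, via enol nonaflate 8 (not isolated)
Conditions: n-C4F9SO2F, phosphazene base P2-Et, DMF, −30 °C to rt
Reagents that add atoms: none
Why: One-pot enol sulfonylation and base-induced elimination (dehydration of an enolisable aldehyde to a terminal alkyne); Cq carries no hydrogen, so no allene can form.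

Step 6
Reactants: 9 (1R)-1-ethynyl-1,3,3-trimethylcyclohexane
Product: 11 methyl 3-[(1R)-1,3,3-trimethylcyclohexyl]prop-2-ynoate, via lithium acetylide 10 (not isolated)
Conditions: n-BuLi, THF, −78 °C; ClCO2Me, −78 to 0 °C
Reagents that add atoms: methyl chloroformate, COC(Cl)=O
Why: C-acylation of a lithium acetylide by a chloroformate.

Step 7
Reactants: 11 methyl 3-[(1R)-1,3,3-trimethylcyclohexyl]prop-2-ynoate; 12 but-3-enylmagnesium bromide
Product: 14 methyl (2E)-2-iodo-3-[(1R)-1,3,3-trimethylcyclohexyl]hepta-2,6-dienoate, via alkenylcopper adduct 13 (not isolated)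
Conditions: 12 (1.3 equiv), CuBr·SMe2 (1.3 equiv), THF, −40 °C; 11, −78 °C; I2, −78 °C
Reagents that add atoms: but-3-enylmagnesium bromide (12), C=CCC[Mg]Br; iodine, II
Why: Carbocupration of an alkynoate (syn conjugate addition) followed by iodinolysis of the alkenylcopper with retention should place the butenyl arm (C3) and iodine cis and the ester (C6) cis to ring C, which fixes the C4=C5 geometry; the bulk of ring C favours the same outcome should the allenoate intervene.

Step 8
Reactants: 14 methyl (2E)-2-iodo-3-[(1R)-1,3,3-trimethylcyclohexyl]hepta-2,6-dienoate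
Product: 15 (2E)-2-iodo-3-[(1R)-1,3,3-trimethylcyclohexyl]hepta-2,6-dien-1-ol
Conditions: i-Bu2AlH (2.5 equiv), CH2Cl2, −78 to 0 °C; aqueous potassium sodium tartrate
Reagents that add atoms: none
Why: Hydride reduction of a conjugated ester to the allylic alcohol; the vinylic C–I bond and the isolated alkene should not react at low temperature.

Step 9
Reactants: 15 (2E)-2-iodo-3-[(1R)-1,3,3-trimethylcyclohexyl]hepta-2,6-dien-1-ol
Product: 16 (5E)-7-bromo-6-iodo-5-[(1R)-1,3,3-trimethylcyclohexyl]hepta-1,5-diene
Conditions: CBr4, PPh3, CH2Cl2, 0 °C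
Reagents that add atoms: carbon tetrabromide, BrC(Br)(Br)Br
Why: Appel bromination of a primary allylic alcohol by SN2 displacement; allylic transposition is blocked because the far alkene carbon is fully substituted.

Step 10
Reactants: 16 (5E)-7-bromo-6-iodo-5-[(1R)-1,3,3-trimethylcyclohexyl]hepta-1,5-diene; 17 (S)-3-hydroxy-γ-butyrolactone, (4S)-4-hydroxyoxolan-2-one
Product: 19 (3S,4S)-4-hydroxy-3-[(2E)-2-iodo-3-[(1R)-1,3,3-trimethylcyclohexyl]hepta-2,6-dien-1-yl]oxolan-2-one, via dilithio lactone dianion 18 (not isolated)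
Conditions: 17, LiN(i-Pr)2 (2.2 equiv), THF, −78 to −40 °C; 16, DMPU, −78 to −30 °C
Reagents that add atoms: (S)-3-hydroxy-γ-butyrolactone (17), O=C1C[C@H](O)CO1
Why: Fráter–Seebach alkylation; the lithium alkoxide on C9 shields one face of the enolate, so the allylic bromide should add trans to it and create C7 with C8 and O9 cis on the future ring A.

Step 11
Reactants: 19 the trans lactone
Product: 20 (2S,3R)-3-[(2E)-2-iodo-3-[(1R)-1,3,3-trimethylcyclohexyl]hepta-2,6-dien-1-yl]butane-1,2,4-triol (C10H2OH, C9HOH, C8H2OH)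
Conditions: LiBH4, THF, 0 °C to rt
Reagents that add atoms: none
Why: Reduction of a lactone to the diol by LiBH4, a hydride that should leave the vinyl iodide intact.

Step 12
Reactants: 20 the triol
Product: 21 C10 mono-tosylate of 20, (2S,3R,5E)-2-hydroxy-3-(hydroxymethyl)-5-iodo-6-[(1R)-1,3,3-trimethylcyclohexyl]deca-5,9-dien-1-yl 4-methylbenzenesulfonate
Conditions: Bu2SnO (5 mol %), TsCl (1.05 equiv), Et3N, CH2Cl2, 0 °C
Reagents that add atoms: 4-methylbenzenesulfonyl chloride, Cc1ccc(cc1)S(Cl)(=O)=O
Why: Tin-catalysed regioselective sulfonylation; the stannylene acetal of the terminal 1,2-diol activates the primary oxygen on C10, while the C8 hydroxyl is more hindered and should react slowly.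

Step 13
Reactants: 21 the C10 mono-tosylate
Product: 22 C8,C9-O-isopropylidene acetal (2,2-dimethyl-1,3-dioxane) of 21, C10 tosylate retained
Conditions: Me2C(OMe)2, PPTS (cat.), CH2Cl2, rt
Reagents that add atoms: 2,2-dimethoxypropane, COC(C)(C)OC
Why: Acetalisation of the remaining 1,3-diol masks both hydroxyls against the organolithium of the next step.

Step 14
Reactants: 22 the acetonide tosylate
Product: 24 ring A acetonide (cis-fused cyclopentane/2,2-dimethyl-1,3-dioxane; exocyclic C5=C4 alkene carrying ring C and the but-3-enyl arm, the arm cis to C10), via vinyllithium 23 (not isolated)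
Conditions: t-BuLi (2.1 equiv), Et2O–pentane, −78 °C; then 0 °C
Reagents that add atoms: none
Why: Iodine–lithium exchange with retention of alkene geometry followed by 5-exo-tet alkylation of the vinyllithium by the primary tosylate (Parham-type cyclialkylation) should close ring A through the C5–C10 bond.

Step 15
Reactants: 24 the ring A acetonide
Product: 25 (1R,2R,4E)-2-(hydroxymethyl)-4-{1-[(1R)-1,3,3-trimethylcyclohexyl]pent-4-en-1-ylidene}cyclopentan-1-ol (9β-OH and 7β-CH2OH, cis)
Conditions: PPTS, MeOH, 40 °C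
Reagents that add atoms: none
Why: Acid-catalysed transacetalisation removes the isopropylidene group; the hindered tetrasubstituted alkene should not be protonated by a pyridinium acid.

Step 16
Reactants: 25 the cis diol
Product: 26 8-O-tert-butyldiphenylsilyl ether of 25 (9β-OH free)
Conditions: t-BuPh2SiCl (1.05 equiv), imidazole, CH2Cl2, 0 °C
Reagents that add atoms: tert-butyl(chloro)diphenylsilane, CC(C)(C)[Si](Cl)(c1ccccc1)c1ccccc1
Why: Silylation of the primary hydroxyl in preference to the hindered secondary one; the large silyl group later shields the β face of ring A.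

Step 17
Reactants: 26 the silyl ether alcohol; 27 vinylboronic acid pinacol ester
Product: 28 (E)-alkenyl pinacolboronate (C1H=C11H–B in place of the terminal alkene of 26)
Conditions: 27 (3 equiv), second-generation Grubbs catalyst (5 mol %), CH2Cl2, 40 °C
Reagents that add atoms: vinylboronic acid pinacol ester (27), C=CB1OC(C)(C)C(C)(C)O1
Why: Olefin cross-metathesis of a terminal alkene with a vinylboronate should give the (E)-alkenylboronate; the tetrasubstituted C4=C5 alkene is inert to the ruthenium carbene.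

Step 18
Reactants: 28 the (E)-alkenyl boronate
Product: 29 (E)-methyl enol ether alcohol (C1H=C11H–OMe; 9β-OH, 8-O-silyl)
Conditions: Cu(OAc)2 (2 equiv), Et3N, MeOH, 4 Å molecular sieves, air, rt
Reagents that add atoms: methanol, CO
Why: Chan–Lam-type oxidative C–O coupling of an alkenylboronate with an alcohol, which keeps the alkene geometry and so should give the (E) enol ether.

Step 19
Reactants: 29 the enol ether alcohol
Product: 30 C9 ketone (β,γ-unsaturated; 7β-CH2OSiPh2t-Bu)
Conditions: Dess–Martin periodinane, pyridine, CH2Cl2, 0 °C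
Reagents that add atoms: none
Why: Dess–Martin oxidation under pyridine buffer should convert the secondary alcohol into the ketone without hydrolysing the enol ether or epimerising C7.

Step 20
Reactants: 30 the C9 ketone
Product: 31 silyl dienol ether, C9(OSiMe2t-Bu)=C10H–C5=C4, tethered through C3–C2 to the (E)-methyl enol ether C1=C11
Conditions: t-BuMe2SiOTf, Et3N, CH2Cl2, −78 °C
Reagents that add atoms: tert-butyldimethylsilyl trifluoromethanesulfonate, CC(C)(C)[Si](C)(C)OS(=O)(=O)C(F)(F)F
Why: Soft enolisation; O-silylation and loss of the doubly activated (α and allylic) C10 proton should give the 2-silyloxy diene regioselectively, with C7 and the C4=C5 geometry unchanged.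

Step 21
Reactants: 31 the silyl dienol ether
Product: 32 bicyclic ketone (rings A and B): C9=O, H10 β, C1 bearing CH(OMe)2 trans to C9, C4=C5 alkene, 7β-CH2OSiPh2t-Bu
Conditions: reticulated vitreous carbon anode, Pt cathode, undivided cell, constant current (8 mA, about 2.2 F/mol), 0.1 M LiClO4 in MeOH/THF (1:1), 2,6-lutidine (4 equiv), rt
Reagents that add atoms: methanol, CO
Why: The 2-silyloxy diene is the most easily oxidised group, so the anode should remove one electron from it, and the radical cation is then captured at C10 by C1 of the tethered methyl enol ether (anodic olefin coupling of two enol ethers, a known reaction type). Ring B closes in a 6-exo mode with respect to the enol ether (C11 stays outside the ring) through a half-chair in which the existing C4=C5 bond holds C3 next to C10; attack at C4 would need a four-membered ring. A second electron transfer turns the C11 radical into an oxocarbenium ion that methanol traps as the dimethyl acetal, and transfer of the silyl group to methanol under lutidine buffer releases the C9 ketone with the alkene left β,γ. C10 is set by C7: the silyloxymethyl arm covers the β face of the flat ring A, so C1 should bond to the α face, trans to C8. C1 is set by the half-chair, with the C11 carbon pseudo-equatorial and therefore trans to C9 (H1 and H10 trans-diaxial). The step needs site selectivity (secured by ring size), facial selectivity (secured by the bulky C7 arm) and oxidation of the dienol ether before the simple enol ether (secured by its lower oxidation potential).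

Step 22
Reactants: 32 the bicyclic ketone
Product: 33 9β-alcohol (OH cis to C8, trans to C1)
Conditions: LiBH(s-Bu)3 (L-Selectride), THF, −78 °C, directly after step 21
Reagents that add atoms: none
Why: Hydride addition to a cyclopentanone by a bulky trialkylborohydride, expected anti to the silyloxymethyl arm on C7 (the arm that steered C1), which would set C9 with the hydroxyl cis to C8 as in 25.

Step 23
Reactants: 33 the 9β-alcohol
Product: 34 C11 aldehyde (9β-OH, 8-O-silyl)
Conditions: PPTS, acetone/H2O, 40 °C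
Reagents that add atoms: water, O
Why: Acid-catalysed acetal hydrolysis; the silyl ether is stable, the equatorial formyl group on C1 is already the more stable epimer, and O9 lies on the face opposite C1 so no lactol can form.

Step 24
Reactants: 34 the C11 aldehyde
Product: 35 9,11-diol (C11H2OH, 9β-OH, 8-O-silyl)
Conditions: NaBH4, MeOH, 0 °C
Reagents that add atoms: none
Why: Borohydride reduction of an aldehyde.

Step 25
Reactants: 35 the 9,11-diol
Product: 36 C11 butyrate (9β-OH free, 8-O-silyl)
Conditions: (n-PrCO)2O (1.1 equiv), Et3N, DMAP (cat.), CH2Cl2, −40 °C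
Reagents that add atoms: butanoic anhydride, CCCC(=O)OC(=O)CCC
Why: DMAP-catalysed acylation, which should take the primary C11 hydroxyl in preference to the hindered secondary C9 hydroxyl.

Step 26
Reactants: 36 the C11 butyrate
Product: 37 8,9-diol butyrate (C8H2OH, 9β-OH)
Conditions: HF·pyridine, THF, 0 °C to rt
Reagents that add atoms: none
Why: Fluoride-induced desilylation under weakly acidic conditions, which should leave the butyrate in place.

Step 27
Reactants: 37 the 8,9-diol butyrate
Product: 39 cis β-hydroxy acid (C8O2H, 9β-OH), via C8 aldehyde 38 (not isolated)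
Conditions: TEMPO (0.2 equiv), PhI(OAc)2 (2.2 equiv), MeCN/H2O (1:1), rt
Reagents that add atoms: water, O
Why: Oxoammonium (TEMPO) oxidation, selective for the primary alcohol and carried through the aldehyde hydrate to the acid.

Step 28
Reactants: 39 the cis β-hydroxy acid
Product: 41 CNP0144861.2 (C8–O9 β-lactone cis-fused to ring A, C11 butyrate), via mixed carboxylic sulfonic anhydride 40 (not isolated)
Conditions: TsCl, pyridine, 0 to 5 °C
Reagents that add atoms: none
Why: β-Lactonisation by carboxyl activation; the cis C9 hydroxyl attacks the mixed anhydride, so C9 keeps its configuration and only the cis-fused lactone can form.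

**Compound list**

1 | isophorone (3,5,5-trimethylcyclohex-2-en-1-one) | CC1=CC(=O)CC(C)(C)C1 | starting material
2 | (1R)-3,5,5-trimethylcyclohex-2-en-1-ol, (R)-isophorol | O[C@H]1C=C(C)CC(C)(C)C1 | intermediate
3 | triethyl orthoacetate | CCOC(C)(OCC)OCC | starting material
4 | mixed ketene acetal, 1-ethoxy-1-[(1R)-3,5,5-trimethylcyclohex-2-en-1-yloxy]ethene | C=C(OCC)O[C@H]1C=C(C)CC(C)(C)C1 | intermediate (not isolated)
5 | ethyl 2-[(1R)-1,5,5-trimethylcyclohex-2-en-1-yl]acetate | CCOC(=O)C[C@]1(C)C=CCC(C)(C)C1 | intermediate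
6 | ethyl 2-[(1R)-1,3,3-trimethylcyclohexyl]acetate | CCOC(=O)C[C@]1(C)CCCC(C)(C)C1 | intermediate
7 | 2-[(1R)-1,3,3-trimethylcyclohexyl]acetaldehyde | O=CC[C@]1(C)CCCC(C)(C)C1 | intermediate
8 | enol nonaflate, 2-[(1R)-1,3,3-trimethylcyclohexyl]ethenyl nonafluorobutane-1-sulfonate (alkene geometry not fixed) | FC(F)(F)C(F)(F)C(F)(F)C(F)(F)S(=O)(=O)OC=C[C@]1(C)CCCC(C)(C)C1 | intermediate (not isolated)
9 | (1R)-1-ethynyl-1,3,3-trimethylcyclohexane | C#C[C@]1(C)CCCC(C)(C)C1 | intermediate
10 | lithium acetylide of 9 | [Li]C#C[C@]1(C)CCCC(C)(C)C1 | intermediate (not isolated)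
11 | methyl 3-[(1R)-1,3,3-trimethylcyclohexyl]prop-2-ynoate | COC(=O)C#C[C@]1(C)CCCC(C)(C)C1 | intermediate
12 | but-3-enylmagnesium bromide | C=CCC[Mg]Br | starting material
13 | alkenylcopper adduct (Cu on C5 cis to the butenyl arm) | COC(=O)/C([Cu])=C(/CCC=C)[C@]1(C)CCCC(C)(C)C1 | intermediate (not isolated)
14 | methyl (2E)-2-iodo-3-[(1R)-1,3,3-trimethylcyclohexyl]hepta-2,6-dienoate | COC(=O)/C(I)=C(/CCC=C)[C@]1(C)CCCC(C)(C)C1 | intermediate
15 | (2E)-2-iodo-3-[(1R)-1,3,3-trimethylcyclohexyl]hepta-2,6-dien-1-ol | OC/C(I)=C(/CCC=C)[C@]1(C)CCCC(C)(C)C1 | intermediate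
16 | (5E)-7-bromo-6-iodo-5-[(1R)-1,3,3-trimethylcyclohexyl]hepta-1,5-diene | BrC/C(I)=C(/CCC=C)[C@]1(C)CCCC(C)(C)C1 | intermediate
17 | (S)-3-hydroxy-γ-butyrolactone, (4S)-4-hydroxyoxolan-2-one | O=C1C[C@H](O)CO1 | starting material
18 | dilithio dianion of 17 (lithium enolate, lithium alkoxide) | [Li]OC1=C[C@H](O[Li])CO1 | intermediate (not isolated)
19 | (3S,4S)-4-hydroxy-3-[(2E)-2-iodo-3-[(1R)-1,3,3-trimethylcyclohexyl]hepta-2,6-dien-1-yl]oxolan-2-one | O=C1OC[C@@H](O)[C@@H]1C/C(I)=C(/CCC=C)[C@]2(C)CCCC(C)(C)C2 | intermediate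
20 | (2S,3R)-3-[(2E)-2-iodo-3-[(1R)-1,3,3-trimethylcyclohexyl]hepta-2,6-dien-1-yl]butane-1,2,4-triol | OC[C@@H](O)[C@@H](CO)C/C(I)=C(/CCC=C)[C@]1(C)CCCC(C)(C)C1 | intermediate
21 | C10 mono-tosylate of 20 | Cc1ccc(cc1)S(=O)(=O)OC[C@@H](O)[C@@H](CO)C/C(I)=C(/CCC=C)[C@]1(C)CCCC(C)(C)C1 | intermediate
22 | C8,C9-O-isopropylidene acetal of 21 (C10 tosylate) | Cc1ccc(cc1)S(=O)(=O)OC[C@H]1OC(C)(C)OC[C@H]1C/C(I)=C(/CCC=C)[C@]2(C)CCCC(C)(C)C2 | intermediate
23 | vinyllithium from 22 (Li on C5 in place of I) | Cc1ccc(cc1)S(=O)(=O)OC[C@H]1OC(C)(C)OC[C@H]1C/C([Li])=C(/CCC=C)[C@]2(C)CCCC(C)(C)C2 | intermediate (not isolated)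
24 | ring A acetonide (cis-fused cyclopentane/2,2-dimethyl-1,3-dioxane, exocyclic C5=C4, butenyl arm cis to C10) | C=CCC/C(=C1/C[C@@H]2COC(C)(C)O[C@@H]2C1)[C@]3(C)CCCC(C)(C)C3 | intermediate
25 | (1R,2R,4E)-2-(hydroxymethyl)-4-{1-[(1R)-1,3,3-trimethylcyclohexyl]pent-4-en-1-ylidene}cyclopentan-1-ol | C=CCC/C(=C1/C[C@H](CO)[C@H](O)C1)[C@]2(C)CCCC(C)(C)C2 | intermediate
26 | 8-O-tert-butyldiphenylsilyl ether of 25 | C=CCC/C(=C1/C[C@H](CO[Si](c2ccccc2)(c2ccccc2)C(C)(C)C)[C@H](O)C1)[C@]3(C)CCCC(C)(C)C3 | intermediate
27 | vinylboronic acid pinacol ester | C=CB1OC(C)(C)C(C)(C)O1 | starting material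
28 | (E)-alkenyl pinacolboronate (C1=C11–B) | CC1(C)OB(OC1(C)C)/C=C/CC/C(=C1/C[C@H](CO[Si](c2ccccc2)(c2ccccc2)C(C)(C)C)[C@H](O)C1)[C@]1(C)CCCC(C)(C)C1 | intermediate
29 | (E)-methyl enol ether alcohol (9β-OH) | CO/C=C/CC/C(=C1/C[C@H](CO[Si](c2ccccc2)(c2ccccc2)C(C)(C)C)[C@H](O)C1)[C@]1(C)CCCC(C)(C)C1 | intermediate
30 | C9 ketone with (E)-methyl enol ether tether | CO/C=C/CC/C(=C1/C[C@H](CO[Si](c2ccccc2)(c2ccccc2)C(C)(C)C)C(=O)C1)[C@]1(C)CCCC(C)(C)C1 | intermediate
31 | silyl dienol ether (key-step precursor) | CO/C=C/CC/C(=C1/C[C@H](CO[Si](c2ccccc2)(c2ccccc2)C(C)(C)C)C(O[Si](C)(C)C(C)(C)C)=C1)[C@]1(C)CCCC(C)(C)C1 | intermediate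
32 | bicyclic C9 ketone with C11 dimethyl acetal (key-step product) | COC(OC)[C@@H]1CCC([C@]2(C)CCCC(C)(C)C2)=C2C[C@H](CO[Si](c3ccccc3)(c3ccccc3)C(C)(C)C)C(=O)[C@H]21 | intermediate
33 | 9β-alcohol of 32 | COC(OC)[C@@H]1CCC([C@]2(C)CCCC(C)(C)C2)=C2C[C@H](CO[Si](c3ccccc3)(c3ccccc3)C(C)(C)C)[C@H](O)[C@H]21 | intermediate
34 | C11 aldehyde | O=C[C@@H]1CCC([C@]2(C)CCCC(C)(C)C2)=C2C[C@H](CO[Si](c3ccccc3)(c3ccccc3)C(C)(C)C)[C@H](O)[C@H]21 | intermediate
35 | 9,11-diol | OC[C@@H]1CCC([C@]2(C)CCCC(C)(C)C2)=C2C[C@H](CO[Si](c3ccccc3)(c3ccccc3)C(C)(C)C)[C@H](O)[C@H]21 | intermediate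
36 | C11 butyrate, 8-O-silyl, 9β-OH | CCCC(=O)OC[C@@H]1CCC([C@]2(C)CCCC(C)(C)C2)=C2C[C@H](CO[Si](c3ccccc3)(c3ccccc3)C(C)(C)C)[C@H](O)[C@H]21 | intermediate
37 | C11 butyrate 8,9-diol | CCCC(=O)OC[C@@H]1CCC([C@]2(C)CCCC(C)(C)C2)=C2C[C@H](CO)[C@H](O)[C@H]21 | intermediate
38 | C8 aldehyde of 37 | CCCC(=O)OC[C@@H]1CCC([C@]2(C)CCCC(C)(C)C2)=C2C[C@H](C=O)[C@H](O)[C@H]21 | intermediate (not isolated)
39 | cis β-hydroxy acid (C8O2H, 9β-OH) | CCCC(=O)OC[C@@H]1CCC([C@]2(C)CCCC(C)(C)C2)=C2C[C@H](C(=O)O)[C@H](O)[C@H]21 | intermediate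
40 | mixed carboxylic 4-methylbenzenesulfonic anhydride of 39 | CCCC(=O)OC[C@@H]1CCC([C@]2(C)CCCC(C)(C)C2)=C2C[C@H](C(=O)OS(=O)(=O)c3ccc(C)cc3)[C@H](O)[C@H]21 | intermediate (not isolated)
41 | CNP0144861.2 | CCCC(=O)OC[C@@H]1CCC([C@]2(C)CCCC(C)(C)C2)=C2C[C@@H]3C(=O)O[C@@H]3[C@H]21 | target

**Count and risks**

Total steps: 28. Longest linear sequence: 28 steps (1 to 41); 3, 12, 17 and 27 are purchased.

Steps most likely to fail:

Step 21. What may go wrong: methanol may capture the radical cation before C1 does, or C1 may add to both faces of C10 because induction from C7 across C9 is weak. The fallback forms the same C1–C10 bond by a reversible two-electron Michael addition; it sets out from 26 and returns at 32. Dess–Martin oxidation of 26 would give the C9 ketone with the butenyl arm F1. Radical nitration of its terminal alkene (AgNO2, TEMPO, 1,2-dichloroethane, 70 °C) would give the (E)-nitroalkene F2. Catalytic DBU would generate the C10 dienolate, which should add to the nitroalkene (6-exo) to give the nitro ketone F3, with C1 and C10 equilibrating to the arrangement of 32. A Nef reaction in methanol (NaOMe, then H2SO4/MeOH at −40 °C) would turn CH2NO2 into the dimethyl acetal 32.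

Step 22. What may go wrong: hydride may be delivered to the β face (anti to ring B instead of anti to the C7 arm), so that the C9 epimer predominates. The fallback sets C9 by SN2 inversion instead of by facial selection; it sets out from 32 and returns at 33. Reduction of 32 with NaBH4 and CeCl3 in MeOH would be used to collect the 9α-alcohol F4. A Mitsunobu reaction (4-nitrobenzoic acid, PPh3, diisopropyl azodicarboxylate, THF) would give the inverted 9β 4-nitrobenzoate F5. Methanolysis (K2CO3, MeOH) would give 33.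

Step 14. What may go wrong: the hindered vinyllithium may be quenched by proton transfer, or may attack the sulfonyl sulfur instead of C10. The fallback replaces the carbanion by a nickel-catalysed reductive coupling of two halides; it sets out from 22 and returns at 24. Finkelstein exchange (NaI, acetone) would give the primary iodide F6. NiI2 with 4,4′-di-tert-butyl-2,2′-bipyridine and Mn powder in N,N-dimethylacetamide should then join the vinyl iodide and the alkyl iodide (5-exo) to give 24 with the alkene geometry kept.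

**Further compounds**

F1 | step 21 | C9 ketone with but-3-enyl arm (oxidation product of 26) | C=CCC/C(=C1/C[C@H](CO[Si](c2ccccc2)(c2ccccc2)C(C)(C)C)C(=O)C1)[C@]1(C)CCCC(C)(C)C1
F2 | step 21 | (E)-nitroalkene (C1H=C11H–NO2) | [O-][N+](=O)/C=C/CC/C(=C1/C[C@H](CO[Si](c2ccccc2)(c2ccccc2)C(C)(C)C)C(=O)C1)[C@]1(C)CCCC(C)(C)C1
F3 | step 21 | bicyclic nitro ketone (C11H2NO2 on C1) | [O-][N+](=O)C[C@@H]1CCC([C@]2(C)CCCC(C)(C)C2)=C2C[C@H](CO[Si](c3ccccc3)(c3ccccc3)C(C)(C)C)C(=O)[C@H]21
F4 | step 22 | 9α-alcohol (C9 epimer of 33) | COC(OC)[C@@H]1CCC([C@]2(C)CCCC(C)(C)C2)=C2C[C@H](CO[Si](c3ccccc3)(c3ccccc3)C(C)(C)C)[C@@H](O)[C@H]21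
F5 | step 22 | 9β 4-nitrobenzoate | COC(OC)[C@@H]1CCC([C@]2(C)CCCC(C)(C)C2)=C2C[C@H](CO[Si](c3ccccc3)(c3ccccc3)C(C)(C)C)[C@H](OC(=O)c3ccc(cc3)[N+]([O-])=O)[C@H]21
F6 | step 14 | primary C10 iodide of the acetonide | IC[C@H]1OC(C)(C)OC[C@H]1C/C(I)=C(/CCC=C)[C@]2(C)CCCC(C)(C)C2
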